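Ring B is cut at C1–C2. Because the 4′-hydroxyl of the pendant ring lies para to the ring carbon that holds C1, a diaryl carbinol at C1 can lose water to a para-quinone methide with C1 as its exocyclic terminus; C2, the α-carbon of an α-benzyloxy β-keto ester tied to ring A through C3 and C4, then adds to C1. This one acid-catalysed operation closes ring B, makes the C1–C2 bond and sets C1 and the quaternary C2. Its precursor is a benzyl 2-(benzyloxy)-3-oxobutanoate whose C4 carries ring A, with the aryl(hydroxy)methyl group ortho to the chain and the 4′-phenol free; a benzyl ester lets one final hydrogenolysis unmask everything.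

Key step: step 7

Numbering: ring B is C1 (CH–aryl), C2, C3, C4 (CH2); ring A is the fused arene; primed locants belong to the pendant ring.
Assumption 1: homovanillic acid itself would brominate ortho to its free phenol, so its O-benzyl ether 1 is the starting material; 1 and benzyl 2-(benzyloxy)acetate 11 are taken as purchased.
Assumption 2: the sense of induction of the phosphoric acid cannot be predicted for this tethered case; it is to be established on the first run, and whichever enantiomer of the acid gives the drawn configuration at C1 is used.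

Step 1
Reactants: 1 2-[4-(benzyloxy)-3-methoxyphenyl]acetic acid
Product: 2 2-[4-(benzyloxy)-2-bromo-5-methoxyphenyl]acetic acid
Conditions: NBS (1.05 equiv), MeCN, 0 → 20 °C, dark
Reagents that add atoms: N-bromosuccinimide, O=C1CCC(=O)N1Br
Why: Electrophilic aromatic bromination; with the phenol capped, the position para to the methoxy group and ortho to the side chain is the most activated open site, whereas a free phenol would steer bromine ortho to OH.

Step 2
Reactants: 3 3,4-dihydroxy-5-methoxybenzaldehyde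
Product: 5 3-(benzyloxy)-4-hydroxy-5-methoxybenzaldehyde, via disodium catecholate 4 (not isolated)
Conditions: NaH (2.1 equiv), DMSO, 20 °C; BnBr (1.0 equiv), 20 °C; aq. HCl
Reagents that add atoms: benzyl bromide, BrCc1ccccc1
Why: Williamson ether synthesis on the dianion: the 3-oxide is not conjugated with the formyl group and is less hindered, so it is the more nucleophilic oxygen and should take the single equivalent of benzyl bromide, leaving the 4-OH free.

Step 3
Reactants: 5 3-(benzyloxy)-4-hydroxy-5-methoxybenzaldehyde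
Product: 6 3-(benzyloxy)-4-[(tert-butyldimethylsilyl)oxy]-5-methoxybenzaldehyde
Conditions: TBSCl (1.2 equiv), imidazole (2.5 equiv), DMF, 20 °C
Reagents that add atoms: tert-butyl(chloro)dimethylsilane, CC(C)(C)[Si](C)(C)Cl
Why: Standard silylation of a phenol; the doubly ortho-substituted aryl silyl ether should survive the organolithium addition and later leave with fluoride.

Step 4
Reactants: 2 2-[4-(benzyloxy)-2-bromo-5-methoxyphenyl]acetic acid; 6 3-(benzyloxy)-4-[(tert-butyldimethylsilyl)oxy]-5-methoxybenzaldehyde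
Product: 10 racemic 2-{4-(benzyloxy)-2-[[3-(benzyloxy)-4-(tert-butyldimethylsilyloxy)-5-methoxyphenyl](triethylsilyloxy)methyl]-5-methoxyphenyl}acetic acid, via aryllithium carboxylate 7 (not isolated), via dilithium alkoxide carboxylate 8 (not isolated), via bis-triethylsilyl derivative 9 (not isolated)
Conditions: 2, n-BuLi (2.05 equiv), THF, −100 °C; 6, −100 → −78 °C; TESCl (2.5 equiv), DMAP (cat.), −78 → 20 °C; aq. NaHCO3/THF; citric acid to pH 5
Reagents that add atoms: chlorotriethylsilane, CC[Si](Cl)(CC)CC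
Why: Low-temperature bromine–lithium exchange on the preformed lithium carboxylate gives an aryllithium that adds 1,2 to aldehyde 6, the alkoxide is silylated before work-up so that it cannot close onto the carboxyl group to an isochromanone, and the silyl ester falls to water; the new carbinol centre is racemic, which is harmless because step 7 erases it.

Step 5
Reactants: 10 racemic 2-{4-(benzyloxy)-2-[[3-(benzyloxy)-4-(tert-butyldimethylsilyloxy)-5-methoxyphenyl](triethylsilyloxy)methyl]-5-methoxyphenyl}acetic acid; 11 benzyl 2-(benzyloxy)acetate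
Product: 14 benzyl 2-(benzyloxy)-4-{4-(benzyloxy)-2-[[3-(benzyloxy)-4-(tert-butyldimethylsilyloxy)-5-methoxyphenyl](triethylsilyloxy)methyl]-5-methoxyphenyl}-3-oxobutanoate (diastereomer mixture), via acyl imidazolide 12 (not isolated), via lithium enolate 13 (not isolated)
Conditions: 10, CDI (1.1 equiv), THF, 20 °C; added to 13 [11 (3.5 equiv), LiN(i-Pr)2 (3.5 equiv), THF, −78 °C]; −78 °C; AcOH
Reagents that add atoms: none
Why: Crossed Claisen condensation: C-acylation of the chelated lithium enolate by the acyl imidazolide at −78 °C should outrun proton transfer (any arylketene formed by elimination is trapped by the same enolate to the same product), with excess enolate taking up the acidic product and the imidazole N–H; C2 forms as a mixture that step 7 erases.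

Step 6
Reactants: 14 benzyl 2-(benzyloxy)-4-{4-(benzyloxy)-2-[[3-(benzyloxy)-4-(tert-butyldimethylsilyloxy)-5-methoxyphenyl](triethylsilyloxy)methyl]-5-methoxyphenyl}-3-oxobutanoate
Product: 15 benzyl 2-(benzyloxy)-4-{4-(benzyloxy)-2-[[3-(benzyloxy)-4-hydroxy-5-methoxyphenyl](hydroxy)methyl]-5-methoxyphenyl}-3-oxobutanoate (diastereomer mixture)
Conditions: TBAF (2.5 equiv), AcOH (2.5 equiv), THF, 0 °C
Reagents that add atoms: none
Why: Fluoride-mediated desilylation, buffered by acetic acid so that neither the keto ester is enolised nor the electron-rich carbinol ionised, removes the alkyl triethylsilyl ether and the aryl tert-butyldimethylsilyl ether, while benzyl ethers and the benzyl ester are inert.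

Step 7
Reactants: 15 benzyl 2-(benzyloxy)-4-{4-(benzyloxy)-2-[[3-(benzyloxy)-4-hydroxy-5-methoxyphenyl](hydroxy)methyl]-5-methoxyphenyl}-3-oxobutanoate
Product: 17 benzyl (1S,2S)-2,7-bis(benzyloxy)-1-[3-(benzyloxy)-4-hydroxy-5-methoxyphenyl]-6-methoxy-3-oxo-1,2,3,4-tetrahydronaphthalene-2-carboxylate, via para-quinone methide 16 (not isolated)
Conditions: the appropriate enantiomer of TRIP [3,3′-bis(2,4,6-triisopropylphenyl)-1,1′-binaphthyl-2,2′-diyl hydrogen phosphate] (10 mol %), PhMe/CH2Cl2 (0.02 M), 0 °C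
Reagents that add atoms: none
Why: Proposed new method: the phosphoric acid protonates the carbinol of 15, water leaves with electron push from the free 4′-OH to give para-quinone methide 16, and the acid, hydrogen-bonded to the quinone oxygen and to the enol O–H of the keto ester, brings the enol carbon C2 onto the exocyclic carbon C1, rearomatising the pendant ring. The closest known reaction type is the chiral-phosphoric-acid-catalysed intermolecular 1,6-addition of 1,3-dicarbonyl compounds to para-quinone methides generated in situ from para-hydroxybenzyl alcohols; a tethered, α-oxygenated nucleophile is the extrapolation. The six-membered ring forms by a 6-(enolendo)-exo-trig closure. C1 is set by the chiral phosphate, which covers one face of the quinone methide in the hydrogen-bonded complex; C2 is set relative to C1 in a half-chair closure in which the quinone methide ring stands pseudoaxial and the bulkier C2 substituent, the benzyl ester, should sit anti to it, giving aryl trans to ester. The step needs C- over O-alkylation, C2 over C4 attack and the trans relation: closure through the enol oxygen is reversible, because the resulting doubly benzylic ether is itself a quinone methide precursor under the acid; the other enolisable carbon, C4, could reach C1 only through a benzocyclobutene; and the trans relation is only biased by the size difference at C2, so it has to be confirmed on 17 (NOE or X-ray) before going on.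

Step 8
Reactants: 17 benzyl (1S,2S)-2,7-bis(benzyloxy)-1-[3-(benzyloxy)-4-hydroxy-5-methoxyphenyl]-6-methoxy-3-oxo-1,2,3,4-tetrahydronaphthalene-2-carboxylate
Product: 18 benzyl (1S,2S)-2,7-bis(benzyloxy)-1-[3-(benzyloxy)-4-hydroxy-5-methoxyphenyl]-6-methoxy-3-methylidene-1,2,3,4-tetrahydronaphthalene-2-carboxylate
Conditions: Cp2Ti(μ-Cl)(μ-CH2)AlMe2 (Tebbe reagent, 2.3 equiv), pyridine (cat.), THF/PhMe, −40 → 0 °C; aq. NaOH
Reagents that add atoms: Tebbe reagent Cp2Ti(μ-Cl)(μ-CH2)AlMe2, C[Al](C)C[Ti](Cl)(C1C=CC=C1)C1C=CC=C1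
Why: Tebbe olefination: the titanium methylidene is non-basic, so the readily enolised β-tetralone carbonyl is methylenated through an oxatitanacyclobutane without enolisation, a ketone reacts faster than the hindered ester, and one equivalent is sacrificed to the phenol, which returns on work-up.

Step 9
Reactants: 18 benzyl (1S,2S)-2,7-bis(benzyloxy)-1-[3-(benzyloxy)-4-hydroxy-5-methoxyphenyl]-6-methoxy-3-methylidene-1,2,3,4-tetrahydronaphthalene-2-carboxylate
Product: 19 benzyl (1S,2S)-2,7-bis(benzyloxy)-1-[3,4-bis(benzyloxy)-5-methoxyphenyl]-6-methoxy-3-methylidene-1,2,3,4-tetrahydronaphthalene-2-carboxylate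
Conditions: BnBr (1.2 equiv), K2CO3 (2 equiv), DMF, 20 → 40 °C
Reagents that add atoms: benzyl bromide, BrCc1ccccc1
Why: Williamson ether synthesis; with the acidic C4–H2 of the ketone gone the phenol is the only site that K2CO3 deprotonates, and its ether guards the electron-rich ring against oxidation in step 10.

Step 10
Reactants: 19 benzyl (1S,2S)-2,7-bis(benzyloxy)-1-[3,4-bis(benzyloxy)-5-methoxyphenyl]-6-methoxy-3-methylidene-1,2,3,4-tetrahydronaphthalene-2-carboxylate
Product: 20 benzyl (1S,2S,3R)-2,7-bis(benzyloxy)-1-[3,4-bis(benzyloxy)-5-methoxyphenyl]-3-hydroxy-3-(hydroxymethyl)-6-methoxy-1,2,3,4-tetrahydronaphthalene-2-carboxylate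
Conditions: OsO4 (5 mol %), NMO (1.5 equiv), acetone/H2O, 20 °C
Reagents that add atoms: osmium tetroxide OsO4 (catalytic oxygen carrier), O=[Os](=O)(=O)=O; N-methylmorpholine N-oxide, C[N+]1([O-])CCOCC1; water, O
Why: Catalytic osmium tetroxide dihydroxylation of a 1,1-disubstituted alkene; the reagent should come from the face opposite the allylic C2 benzyloxy group and the C1 aryl ring, which share one side of ring B, so that the C3 hydroxyl ends up trans to the C2 ether (3R) by substrate control.

Step 11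
Reactants: 20 benzyl (1S,2S,3R)-2,7-bis(benzyloxy)-1-[3,4-bis(benzyloxy)-5-methoxyphenyl]-3-hydroxy-3-(hydroxymethyl)-6-methoxy-1,2,3,4-tetrahydronaphthalene-2-carboxylate
Product: 21 plicatic acid
Conditions: H2 (1 atm), Pd(OH)2 on carbon, MeOH/EtOAc, 20 °C
Reagents that add atoms: none
Why: Hydrogenolysis cleaves the four benzyl ethers and the benzyl ester in one neutral operation, no stereocentre is touched, and the air-sensitive catechol never meets base.

Compound list

1 | 2-[4-(benzyloxy)-3-methoxyphenyl]acetic acid (O-benzyl homovanillic acid) | COc1cc(CC(=O)O)ccc1OCc1ccccc1 | starting material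
2 | 2-[4-(benzyloxy)-2-bromo-5-methoxyphenyl]acetic acid | COc1cc(CC(=O)O)c(Br)cc1OCc1ccccc1 | intermediate
3 | 3,4-dihydroxy-5-methoxybenzaldehyde | COc1cc(C=O)cc(O)c1O | starting material
4 | disodium 5-formyl-3-methoxybenzene-1,2-diolate (not isolated) | [Na+].[Na+].COc1cc(C=O)cc([O-])c1[O-] | intermediate
5 | 3-(benzyloxy)-4-hydroxy-5-methoxybenzaldehyde | COc1cc(C=O)cc(OCc2ccccc2)c1O | intermediate
6 | 3-(benzyloxy)-4-[(tert-butyldimethylsilyl)oxy]-5-methoxybenzaldehyde | COc1cc(C=O)cc(OCc2ccccc2)c1O[Si](C)(C)C(C)(C)C | intermediate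
7 | lithium 2-[4-(benzyloxy)-2-lithio-5-methoxyphenyl]acetate (not isolated) | [Li+].COc1cc(CC(=O)[O-])c([Li])cc1OCc1ccccc1 | intermediate
8 | dilithium alkoxide carboxylate of 2-{4-(benzyloxy)-2-[[3-(benzyloxy)-4-(tert-butyldimethylsilyloxy)-5-methoxyphenyl](hydroxy)methyl]-5-methoxyphenyl}acetic acid, racemic (not isolated) | [Li+].[Li+].COc1cc(CC(=O)[O-])c(cc1OCc1ccccc1)C([O-])c1cc(OCc2ccccc2)c(O[Si](C)(C)C(C)(C)C)c(OC)c1 | intermediate
9 | triethylsilyl 2-{4-(benzyloxy)-2-[[3-(benzyloxy)-4-(tert-butyldimethylsilyloxy)-5-methoxyphenyl](triethylsilyloxy)methyl]-5-methoxyphenyl}acetate, racemic (not isolated) | COc1cc(CC(=O)O[Si](CC)(CC)CC)c(cc1OCc1ccccc1)C(O[Si](CC)(CC)CC)c1cc(OCc2ccccc2)c(O[Si](C)(C)C(C)(C)C)c(OC)c1 | intermediate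
10 | 2-{4-(benzyloxy)-2-[[3-(benzyloxy)-4-(tert-butyldimethylsilyloxy)-5-methoxyphenyl](triethylsilyloxy)methyl]-5-methoxyphenyl}acetic acid, racemic | COc1cc(CC(=O)O)c(cc1OCc1ccccc1)C(O[Si](CC)(CC)CC)c1cc(OCc2ccccc2)c(O[Si](C)(C)C(C)(C)C)c(OC)c1 | intermediate
11 | benzyl 2-(benzyloxy)acetate | O=C(COCc1ccccc1)OCc1ccccc1 | starting material
12 | acyl imidazolide of 10, the 1-(1H-imidazol-1-yl)ethan-1-one in place of the acid (not isolated) | COc1cc(CC(=O)n2ccnc2)c(cc1OCc1ccccc1)C(O[Si](CC)(CC)CC)c1cc(OCc2ccccc2)c(O[Si](C)(C)C(C)(C)C)c(OC)c1 | intermediate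
13 | lithium enolate of 11, lithium 1,2-bis(benzyloxy)ethen-1-olate (not isolated) | [Li+].[O-]C(OCc1ccccc1)=COCc1ccccc1 | intermediate
14 | benzyl 2-(benzyloxy)-4-{4-(benzyloxy)-2-[[3-(benzyloxy)-4-(tert-butyldimethylsilyloxy)-5-methoxyphenyl](triethylsilyloxy)methyl]-5-methoxyphenyl}-3-oxobutanoate, mixture of diastereomers | COc1cc(CC(=O)C(OCc2ccccc2)C(=O)OCc2ccccc2)c(cc1OCc1ccccc1)C(O[Si](CC)(CC)CC)c1cc(OCc2ccccc2)c(O[Si](C)(C)C(C)(C)C)c(OC)c1 | intermediate
15 | benzyl 2-(benzyloxy)-4-{4-(benzyloxy)-2-[[3-(benzyloxy)-4-hydroxy-5-methoxyphenyl](hydroxy)methyl]-5-methoxyphenyl}-3-oxobutanoate, mixture of diastereomers at the carbinol and C2 (may rest partly as the cyclic hemiketal of the carbinol oxygen on the C3 ketone) | COc1cc(CC(=O)C(OCc2ccccc2)C(=O)OCc2ccccc2)c(cc1OCc1ccccc1)C(O)c1cc(OCc2ccccc2)c(O)c(OC)c1 | intermediate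
16 | para-quinone methide, benzyl 2-(benzyloxy)-4-{4-(benzyloxy)-2-[(3-(benzyloxy)-5-methoxy-4-oxocyclohexa-2,5-dien-1-ylidene)methyl]-5-methoxyphenyl}-3-oxobutanoate, alkene geometry and C2 undefined (not isolated) | COC1=CC(=Cc2cc(OCc3ccccc3)c(OC)cc2CC(=O)C(OCc2ccccc2)C(=O)OCc2ccccc2)C=C(OCc2ccccc2)C1=O | intermediate
17 | benzyl (1S,2S)-2,7-bis(benzyloxy)-1-[3-(benzyloxy)-4-hydroxy-5-methoxyphenyl]-6-methoxy-3-oxo-1,2,3,4-tetrahydronaphthalene-2-carboxylate | COc1cc2c(cc1OCc1ccccc1)[C@H](c1cc(OCc3ccccc3)c(O)c(OC)c1)[C@@](OCc3ccccc3)(C(=O)OCc3ccccc3)C(=O)C2 | intermediate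
18 | benzyl (1S,2S)-2,7-bis(benzyloxy)-1-[3-(benzyloxy)-4-hydroxy-5-methoxyphenyl]-6-methoxy-3-methylidene-1,2,3,4-tetrahydronaphthalene-2-carboxylate | COc1cc2c(cc1OCc1ccccc1)[C@H](c1cc(OCc3ccccc3)c(O)c(OC)c1)[C@@](OCc3ccccc3)(C(=O)OCc3ccccc3)C(=C)C2 | intermediate
19 | benzyl (1S,2S)-2,7-bis(benzyloxy)-1-[3,4-bis(benzyloxy)-5-methoxyphenyl]-6-methoxy-3-methylidene-1,2,3,4-tetrahydronaphthalene-2-carboxylate | COc1cc2c(cc1OCc1ccccc1)[C@H](c1cc(OCc3ccccc3)c(OCc3ccccc3)c(OC)c1)[C@@](OCc3ccccc3)(C(=O)OCc3ccccc3)C(=C)C2 | intermediate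
20 | benzyl (1S,2S,3R)-2,7-bis(benzyloxy)-1-[3,4-bis(benzyloxy)-5-methoxyphenyl]-3-hydroxy-3-(hydroxymethyl)-6-methoxy-1,2,3,4-tetrahydronaphthalene-2-carboxylate | COc1cc2c(cc1OCc1ccccc1)[C@H](c1cc(OCc3ccccc3)c(OCc3ccccc3)c(OC)c1)[C@@](OCc3ccccc3)(C(=O)OCc3ccccc3)[C@](O)(CO)C2 | intermediate
21 | plicatic acid, (1S,2S,3R)-1-(3,4-dihydroxy-5-methoxyphenyl)-2,3,7-trihydroxy-3-(hydroxymethyl)-6-methoxy-1,2,3,4-tetrahydronaphthalene-2-carboxylic acid | COc1cc2c(cc1O)[C@H](c1cc(O)c(O)c(OC)c1)[C@@](O)(C(=O)O)[C@](O)(CO)C2 | target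

Total steps: 11. Longest linear sequence: 10 steps (3 → 21 through steps 2–11); the ring-A branch (steps 1 and 4–11) is 9.

Steps most likely to fail

Step 7 (key step). What may go wrong: the closure runs outside the chiral hydrogen-bonded complex (background acid catalysis, or a loose fit of the tethered enol in the catalyst pocket), so that enantiofacial control at C1 is lost. Fallback, known chemistry throughout: starting from 15, an achiral acid (diphenyl phosphate, 10 mol %, CH2Cl2, 20 °C) effects the same dehydrative alkylation of the 1,3-dicarbonyl unit by the benzhydrol, an established reaction type. It should give the racemate, that is 17 together with its mirror image benzyl (1R,2R)-2,7-bis(benzyloxy)-1-[3-(benzyloxy)-4-hydroxy-5-methoxyphenyl]-6-methoxy-3-oxo-1,2,3,4-tetrahydronaphthalene-2-carboxylate F1. Preparative chromatography on a chiral stationary phase separates the two, and the route is rejoined at 17 (step 8).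

Step 4. What may go wrong: the alkoxide is not trapped cleanly and closes onto the carboxyl group (lactonisation), so that the open, silyl-protected acid 10 is not obtained. Fallback: starting from 2 and 6, the same exchange and addition are quenched with aqueous acid and no chlorosilane, so that closure goes to completion and gives the lactone racemic 7-(benzyloxy)-1-[3-(benzyloxy)-4-(tert-butyldimethylsilyloxy)-5-methoxyphenyl]-6-methoxyisochroman-3-one F2. Aminolysis with MeNH(OMe)·HCl and i-PrMgCl (THF, −20 °C) opens it to the hydroxy N-methoxy-N-methylamide F3, and TESCl with imidazole (DMF) gives its triethylsilyl ether F4. F4 then acylates lithium enolate 13 (THF, −78 → 0 °C) to give 14, where the route is rejoined, with acid 10 and step 5 bypassed.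

Step 10. What may go wrong: poor facial selectivity in the osmylation, if a ring conformer with a pseudoaxial ester leaves both faces of the alkene similarly open. Fallback: deliver the C3 oxygen from the C2 carboxyl group, which sits on the required face. Starting from 19, LiOH (THF/MeOH/H2O, 50 °C) gives the methylidene acid F5. I2 and NaHCO3 (MeCN, 0 °C, dark), the kinetic iodolactonisation of a β,γ-unsaturated acid, give the cis-fused iodomethyl β-lactone F6, in which C3–O is necessarily syn to the carboxyl carbon. Aqueous KOH in THF opens the lactone at the acyl carbon, the C3 alkoxide displaces iodide to the spiro-epoxy acid F7 (not isolated), and hydroxide opens the epoxide at CH2 to the dihydroxy acid F8. Hydrogenolysis under the conditions of step 11 then gives 21.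

Further compounds

F1 | step 7 | benzyl (1R,2R)-2,7-bis(benzyloxy)-1-[3-(benzyloxy)-4-hydroxy-5-methoxyphenyl]-6-methoxy-3-oxo-1,2,3,4-tetrahydronaphthalene-2-carboxylate (mirror image of 17) | COc1cc2c(cc1OCc1ccccc1)[C@@H](c1cc(OCc3ccccc3)c(O)c(OC)c1)[C@](OCc3ccccc3)(C(=O)OCc3ccccc3)C(=O)C2
F2 | step 4 | racemic 7-(benzyloxy)-1-[3-(benzyloxy)-4-(tert-butyldimethylsilyloxy)-5-methoxyphenyl]-6-methoxyisochroman-3-one | COc1cc2c(cc1OCc1ccccc1)C(c1cc(OCc3ccccc3)c(O[Si](C)(C)C(C)(C)C)c(OC)c1)OC(=O)C2
F3 | step 4 | racemic 2-{4-(benzyloxy)-2-[[3-(benzyloxy)-4-(tert-butyldimethylsilyloxy)-5-methoxyphenyl](hydroxy)methyl]-5-methoxyphenyl}-N-methoxy-N-methylacetamide | COc1cc(CC(=O)N(C)OC)c(cc1OCc1ccccc1)C(O)c1cc(OCc2ccccc2)c(O[Si](C)(C)C(C)(C)C)c(OC)c1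
F4 | step 4 | racemic 2-{4-(benzyloxy)-2-[[3-(benzyloxy)-4-(tert-butyldimethylsilyloxy)-5-methoxyphenyl](triethylsilyloxy)methyl]-5-methoxyphenyl}-N-methoxy-N-methylacetamide | COc1cc(CC(=O)N(C)OC)c(cc1OCc1ccccc1)C(O[Si](CC)(CC)CC)c1cc(OCc2ccccc2)c(O[Si](C)(C)C(C)(C)C)c(OC)c1
F5 | step 10 | (1S,2S)-2,7-bis(benzyloxy)-1-[3,4-bis(benzyloxy)-5-methoxyphenyl]-6-methoxy-3-methylidene-1,2,3,4-tetrahydronaphthalene-2-carboxylic acid | COc1cc2c(cc1OCc1ccccc1)[C@H](c1cc(OCc3ccccc3)c(OCc3ccccc3)c(OC)c1)[C@@](OCc3ccccc3)(C(=O)O)C(=C)C2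
F6 | step 10 | iodomethyl β-lactone of F5: the C2 carboxyl closed onto C3 as a cis-fused oxetan-2-one, C3 bearing CH2I, C1 and C2 as in 19, C3–O on the face of the carboxyl carbon | COc1cc2c(cc1OCc1ccccc1)[C@H](c1cc(OCc3ccccc3)c(OCc3ccccc3)c(OC)c1)[C@@]1(OCc3ccccc3)C(=O)O[C@@]1(CI)C2
F7 | step 10 | spiro-epoxy acid: (1S,2S)-2,7-bis(benzyloxy)-1-[3,4-bis(benzyloxy)-5-methoxyphenyl]-6-methoxy-tetralin-2-carboxylic acid with a spiro-oxirane at C3, epoxide oxygen on the face of the carboxyl group (not isolated) | COc1cc2c(cc1OCc1ccccc1)[C@H](c1cc(OCc3ccccc3)c(OCc3ccccc3)c(OC)c1)[C@@](OCc3ccccc3)(C(=O)O)[C@]1(CO1)C2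
F8 | step 10 | (1S,2S,3R)-2,7-bis(benzyloxy)-1-[3,4-bis(benzyloxy)-5-methoxyphenyl]-3-hydroxy-3-(hydroxymethyl)-6-methoxy-1,2,3,4-tetrahydronaphthalene-2-carboxylic acid | COc1cc2c(cc1OCc1ccccc1)[C@H](c1cc(OCc3ccccc3)c(OCc3ccccc3)c(OC)c1)[C@@](OCc3ccccc3)(C(=O)O)[C@](O)(CO)C2
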